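**Strategy.** The dihydropyran ring (ring D) of the 2,2-dimethylchroman is cut at C4a–C4 and C3–C2 (chroman numbering). What remains is the aryl oxocarbenium ion of acetone, which is an ionised catechol acetonide: C2, both methyls, O1 and the C8 oxygen are all present in 2,2-dimethyl-1,3-benzodioxole. In the key step a chiral silylium-type acid opens this ketal, and the cationic 2-oxadiene C4a=C8a–O1=C2 takes up a (Z)-enediol bis-silyl ether (C3, C4) in a stepwise formal [4+2] (oxa-Povarov) reaction. This gives the protected trans-3,4-diol with both stereocentres and frees O8 as its silyl ether. C–H borylation at C6 and an asymmetric conjugate addition to a chromone then build the flavanone.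

Key step: step 2

Assumption: the sense of induction is taken as (R)-t-BuPyOx → 2S in step 5 (by analogy with cyclic enones); if it proves opposite, the mirror-image catalyst is used. The enantiomer of the IDPi in step 2 is chosen so that the 3R chroman is formed.

Step 1
Reactants: 1 (tert-butyldimethylsilyloxy)acetaldehyde
Product: 2 (Z)-1,2-bis(tert-butyldimethylsilyloxy)ethene
Conditions: TBSOTf, Et3N, CH2Cl2, 0 °C → rt
Reagents that add atoms: tert-butyldimethylsilyl trifluoromethanesulfonate (TBSOTf), CC(C)(C)[Si](C)(C)OS(=O)(=O)C(F)(F)F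
Why: Soft enolisation of the aldehyde and O-silylation (silyl enol ether formation); the (Z)-isomer should predominate because 1,2-dioxygenated alkenes prefer the cis geometry, and it is purified by distillation.

Step 2
Reactants: 3 2,2-dimethyl-1,3-benzodioxole (catechol acetonide); 2 (Z)-1,2-bis(tert-butyldimethylsilyloxy)ethene (excess; two equivalents enter the equation, one supplying C3/C4 and one the silyl group on O8)
Product: 6 (3R,4S)-3,4,8-tris(tert-butyldimethylsilyloxy)-2,2-dimethylchromane, via aryl oxocarbenium ion 4 (not isolated), via open-chain silyloxocarbenium ion 5 (not isolated)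
Conditions: IDPi (BINOL-derived N-triflyl imidodiphosphorimidate with 3,3′-aryl groups, 5 mol%; one enantiomer, chosen for 3R in 6), 2 (4 equiv, slow addition), toluene, −60 → −20 °C
Reagents that add atoms: none
Why: Proposed new method: the silylated acid (formed from the IDPi and 2) silylates one ketal oxygen of 3 and opens the dioxole to the aryl oxocarbenium ion 4; the carbon terminus of 2 adds to C2 (Mukaiyama-type, C3–C2 bond) to give 5, C4a then attacks C4 (Friedel–Crafts, C4a–C4 bond), and the proton lost on rearomatisation is taken up by a second equivalent of 2, which returns the silylium catalyst. The closest known reaction types are the SnCl4-promoted oxa-Povarov reaction of aryl oxocarbenium ions with alkenes and IDPi-silylium Mukaiyama-type additions of enol silanes to acetal-derived oxocarbenium ions and to non-prochiral cations; a catechol ketal as the oxocarbenium source and an enediol ether as the two-carbon partner have not been shown. Ring D is closed stepwise in a formal [4+2] manner, the ring-forming event being a 6-exo-trig attack of the arene on the C4=O+ bond of 5. C3 is set under catalyst control, the confined chiral anion paired with 4 selecting one face of the enol ether; C4, still trigonal in 5, is set under substrate control in a chair-like closure that places its silyloxy group trans to that on C3, and reversible ionisation at the benzylic C4 would funnel any cis isomer to trans. The step needs regioselective ketal opening and ring closure, which the substrate secures by symmetry (both C–O bonds of 3 are equivalent) and by the fact that the only free ortho position of 4 is C4a. Low temperature is needed so that the benzylic silyl ether of 6 does not ionise irreversibly.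

Step 3
Reactants: 6 (3R,4S)-3,4,8-tris(tert-butyldimethylsilyloxy)-2,2-dimethylchromane
Product: 8 [(3R,4S)-3,4,8-tris(tert-butyldimethylsilyloxy)-2,2-dimethylchroman-6-yl]boronic acid, via pinacol boronate 7 (not isolated)
Conditions: [Ir(cod)OMe]2 (1.5 mol%), 4,4′-di-tert-butyl-2,2′-bipyridine (3 mol%), B2pin2, THF, 80 °C; then NaIO4, NH4OAc, acetone/H2O, rt
Reagents that add atoms: bis(pinacolato)diboron (B2pin2), CC1(C)OB(OC1(C)C)B1OC(C)(C)C(C)(C)O1; water, O
Why: Iridium-catalysed aromatic C–H borylation is sterically governed and C6–H is the only ring-B hydrogen without an ortho substituent (C5–H lies next to C4a, C7–H next to the C8 silyloxy group); periodate then removes the pinacol by glycol cleavage to give the boronic acid.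

Step 4
Reactants: 9 7-hydroxy-4H-chromen-4-one
Product: 10 7-(tert-butyldimethylsilyloxy)-4H-chromen-4-one
Conditions: TBSCl, imidazole, DMF, rt
Reagents that add atoms: tert-butyldimethylsilyl chloride (TBSCl), CC(C)(C)[Si](C)(C)Cl
Why: Imidazole-mediated O-silylation of the phenol; it keeps the acidic 7-hydroxyl away from palladium in the next step and joins the silyl set removed at the end.

Step 5
Reactants: 8 [(3R,4S)-3,4,8-tris(tert-butyldimethylsilyloxy)-2,2-dimethylchroman-6-yl]boronic acid; 10 7-(tert-butyldimethylsilyloxy)-4H-chromen-4-one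
Product: 11 (2S)-7-(tert-butyldimethylsilyloxy)-2-[(3R,4S)-3,4,8-tris(tert-butyldimethylsilyloxy)-2,2-dimethylchroman-6-yl]chroman-4-one
Conditions: Pd(OCOCF3)2 (5 mol%), (R)-4-tert-butyl-2-(pyridin-2-yl)-4,5-dihydrooxazole ((R)-t-BuPyOx, 6 mol%), NH4PF6 (30 mol%), H2O (5 equiv), ClCH2CH2Cl, 60 °C
Reagents that add atoms: none
Why: Asymmetric conjugate addition of an arylboronic acid to a chromone with a cationic divalent palladium pyridine-oxazoline catalyst: the aryl–palladium species from transmetallation inserts C2=C3 of the chromone and water protonates the palladium enolate; the flavanone stereocentre is set under catalyst control by the ligand, the chroman stereocentres being too remote to interfere.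

Step 6
Reactants: 11 (2S)-7-(tert-butyldimethylsilyloxy)-2-[(3R,4S)-3,4,8-tris(tert-butyldimethylsilyloxy)-2,2-dimethylchroman-6-yl]chroman-4-one
Product: 12 (2S)-7-hydroxy-2-[(3R,4S)-3,4,8-trihydroxy-2,2-dimethylchroman-6-yl]chroman-4-one (CNP0281318.3)
Conditions: HF·pyridine, pyridine, THF, 0 °C → rt
Reagents that add atoms: none
Why: Fluoride-mediated global desilylation of the four silyl ethers; the buffered, non-basic medium should spare the flavanone stereocentre (which would racemise in base by ring-opening to the chalcone) and the benzylic C4 hydroxyl.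

**Compound list**

1 | (tert-butyldimethylsilyloxy)acetaldehyde | O=CCO[Si](C)(C)C(C)(C)C | starting material
2 | (Z)-1,2-bis(tert-butyldimethylsilyloxy)ethene | CC(C)(C)[Si](C)(C)O/C=C\O[Si](C)(C)C(C)(C)C | intermediate
3 | 2,2-dimethyl-1,3-benzodioxole (catechol acetonide) | CC1(C)Oc2ccccc2O1 | starting material
4 | isopropylidene[2-(tert-butyldimethylsilyloxy)phenyl]oxonium ion (ring-opened, O-silylated 3; cation, counter-ion the IDPi anion) | CC(C)=[O+]c1ccccc1O[Si](C)(C)C(C)(C)C | intermediate
5 | (tert-butyldimethylsilyl){(2S)-2-(tert-butyldimethylsilyloxy)-3-[2-(tert-butyldimethylsilyloxy)phenoxy]-3-methylbutylidene}oxonium ion (cation, counter-ion the IDPi anion; same spatial arrangement as C3 of 6) | CC(C)(Oc1ccccc1O[Si](C)(C)C(C)(C)C)[C@H](O[Si](C)(C)C(C)(C)C)C=[O+][Si](C)(C)C(C)(C)C | intermediate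
6 | (3R,4S)-3,4,8-tris(tert-butyldimethylsilyloxy)-2,2-dimethylchromane (trans) | CC1(C)Oc2c(O[Si](C)(C)C(C)(C)C)cccc2[C@H](O[Si](C)(C)C(C)(C)C)[C@H]1O[Si](C)(C)C(C)(C)C | intermediate
7 | (3R,4S)-3,4,8-tris(tert-butyldimethylsilyloxy)-2,2-dimethyl-6-(4,4,5,5-tetramethyl-1,3,2-dioxaborolan-2-yl)chromane | CC1(C)Oc2c(O[Si](C)(C)C(C)(C)C)cc(B3OC(C)(C)C(C)(C)O3)cc2[C@H](O[Si](C)(C)C(C)(C)C)[C@H]1O[Si](C)(C)C(C)(C)C | intermediate
8 | [(3R,4S)-3,4,8-tris(tert-butyldimethylsilyloxy)-2,2-dimethylchroman-6-yl]boronic acid | CC1(C)Oc2c(O[Si](C)(C)C(C)(C)C)cc(B(O)O)cc2[C@H](O[Si](C)(C)C(C)(C)C)[C@H]1O[Si](C)(C)C(C)(C)C | intermediate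
9 | 7-hydroxy-4H-chromen-4-one | O=c1ccoc2cc(O)ccc12 | starting material
10 | 7-(tert-butyldimethylsilyloxy)-4H-chromen-4-one | O=c1ccoc2cc(O[Si](C)(C)C(C)(C)C)ccc12 | intermediate
11 | (2S)-7-(tert-butyldimethylsilyloxy)-2-[(3R,4S)-3,4,8-tris(tert-butyldimethylsilyloxy)-2,2-dimethylchroman-6-yl]chroman-4-one | CC1(C)Oc2c(O[Si](C)(C)C(C)(C)C)cc([C@@H]3CC(=O)c4ccc(O[Si](C)(C)C(C)(C)C)cc4O3)cc2[C@H](O[Si](C)(C)C(C)(C)C)[C@H]1O[Si](C)(C)C(C)(C)C | intermediate
12 | (2S)-7-hydroxy-2-[(3R,4S)-3,4,8-trihydroxy-2,2-dimethylchroman-6-yl]chroman-4-one | CC1(C)Oc2c(O)cc([C@@H]3CC(=O)c4ccc(O)cc4O3)cc2[C@H](O)[C@H]1O | target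

**Step count.** Total: 6 steps. Longest linear sequence: 5 steps (steps 1, 2, 3, 5, 6); step 4 is a one-step side branch.

**Steps most likely to fail**

1. Step 2 (the proposed new method). The catechol ketal may resist opening by the silylated acid at low temperature. Acid-triggered self-aldolisation may consume the enediol ether faster than the oxocarbenium ion intercepts it. The chiral anion may discriminate the faces of the enol ether poorly. The benzylic silyl ether at C4 may ionise again and erode the product. The fallback uses known chemistry only, sets out from 3 and comes back at 6. Aqueous trifluoroacetic acid cleaves the ketal of 3 to catechol F1. Mono-O-alkylation with 3-chloro-3-methylbut-1-yne (CuCl2·2H2O cat., DBU, MeCN, 0 °C, excess diol) should give 2-[(2-methylbut-3-yn-2-yl)oxy]phenol F2. Heating in N,N-diethylaniline (aryl propargyl ether Claisen rearrangement, 1,5-hydrogen shift and oxa-6π electrocyclisation) should give 2,2-dimethyl-2H-chromen-8-ol F3. TBSCl/imidazole gives tert-butyl[(2,2-dimethyl-2H-chromen-8-yl)oxy]dimethylsilane F4. Jacobsen–Katsuki epoxidation with the (R,R)-enantiomer of N,N′-bis(3,5-di-tert-butylsalicylidene)-1,2-cyclohexanediaminomanganese chloride (a trivalent manganese complex), NaOCl and 4-phenylpyridine N-oxide should give (3R,4R)-8-(tert-butyldimethylsilyloxy)-3,4-epoxy-2,2-dimethylchromane F5. Dilute HClO4 in THF/H2O should open the epoxide at the benzylic C4 with inversion to (3R,4S)-8-(tert-butyldimethylsilyloxy)-2,2-dimethylchromane-3,4-diol F6. TBSOTf/2,6-lutidine then gives 6.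

2. Step 5. Protodeboronation of the electron-rich boronic acid may outrun transmetallation, the insertion may show insufficient facial selectivity on this bulky aryl group, and aryl silyl ethers may be lost in the aqueous medium. The fallback sets out from 8 and 10 and comes back at 11. An oxidative Heck-type coupling (Pd(OCOCF3)2, O2, DMSO), in which the palladium enolate undergoes β-hydride elimination instead of protonation, should give 7-(tert-butyldimethylsilyloxy)-2-[(3R,4S)-3,4,8-tris(tert-butyldimethylsilyloxy)-2,2-dimethylchroman-6-yl]-4H-chromen-4-one F7. Asymmetric hydrogenation with a chiral ruthenium N-heterocyclic carbene catalyst made from Ru(cod)(2-methylallyl)2 should give (2S,4S)-7-(tert-butyldimethylsilyloxy)-2-[(3R,4S)-3,4,8-tris(tert-butyldimethylsilyloxy)-2,2-dimethylchroman-6-yl]chroman-4-ol F8. Oxidation of the secondary alcohol with Dess–Martin periodinane then gives 11.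

3. Step 3. C–H activation may be sluggish on the crowded arene, or the aryl silyl ether may hydrolyse during the oxidative cleavage of the pinacol ester. The fallback sets out from 6 and comes back at 8. Bromination with N-bromosuccinimide in MeCN at 0 °C should occur para to the ring oxygen O1, because the positions ortho and para to the bulkier, less donating C8 silyloxy group are disfavoured. It should give (3R,4S)-6-bromo-3,4,8-tris(tert-butyldimethylsilyloxy)-2,2-dimethylchromane F9. Bromine–lithium exchange (n-BuLi, THF, −78 °C), B(OiPr)3 and aqueous NH4Cl work-up then give 8.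

**Further compounds**

F1 | step 2 | catechol (benzene-1,2-diol) | Oc1ccccc1O
F2 | step 2 | 2-[(2-methylbut-3-yn-2-yl)oxy]phenol | C#CC(C)(C)Oc1ccccc1O
F3 | step 2 | 2,2-dimethyl-2H-chromen-8-ol | CC1(C)C=Cc2cccc(O)c2O1
F4 | step 2 | tert-butyl[(2,2-dimethyl-2H-chromen-8-yl)oxy]dimethylsilane | CC1(C)C=Cc2cccc(O[Si](C)(C)C(C)(C)C)c2O1
F5 | step 2 | (3R,4R)-8-(tert-butyldimethylsilyloxy)-3,4-epoxy-2,2-dimethylchromane | CC1(C)Oc2c(O[Si](C)(C)C(C)(C)C)cccc2[C@H]3O[C@@H]13
F6 | step 2 | (3R,4S)-8-(tert-butyldimethylsilyloxy)-2,2-dimethylchromane-3,4-diol | CC1(C)Oc2c(O[Si](C)(C)C(C)(C)C)cccc2[C@H](O)[C@H]1O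
F7 | step 5 | 7-(tert-butyldimethylsilyloxy)-2-[(3R,4S)-3,4,8-tris(tert-butyldimethylsilyloxy)-2,2-dimethylchroman-6-yl]-4H-chromen-4-one | CC1(C)Oc2c(O[Si](C)(C)C(C)(C)C)cc(-c3cc(=O)c4ccc(O[Si](C)(C)C(C)(C)C)cc4o3)cc2[C@H](O[Si](C)(C)C(C)(C)C)[C@H]1O[Si](C)(C)C(C)(C)C
F8 | step 5 | (2S,4S)-7-(tert-butyldimethylsilyloxy)-2-[(3R,4S)-3,4,8-tris(tert-butyldimethylsilyloxy)-2,2-dimethylchroman-6-yl]chroman-4-ol | CC1(C)Oc2c(O[Si](C)(C)C(C)(C)C)cc([C@@H]3C[C@H](O)c4ccc(O[Si](C)(C)C(C)(C)C)cc4O3)cc2[C@H](O[Si](C)(C)C(C)(C)C)[C@H]1O[Si](C)(C)C(C)(C)C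
F9 | step 3 | (3R,4S)-6-bromo-3,4,8-tris(tert-butyldimethylsilyloxy)-2,2-dimethylchromane | CC1(C)Oc2c(O[Si](C)(C)C(C)(C)C)cc(Br)cc2[C@H](O[Si](C)(C)C(C)(C)C)[C@H]1O[Si](C)(C)C(C)(C)C
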